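The carbocycle is numbered C1 (alkene carbon bearing the C7H2OBz arm), C2 (alkene CH) and C3–C6 (carbinol carbons, benzoate on O5). Everything rests on cutting the only C=C bond of this cyclohexene ring, C1=C2: in the precursor each of these carbons carries a terminal methylene group in an acyclic 1,7-diene, and ring-closing olefin metathesis forges the six-membered carbocycle in one operation with all four stereocentres and the O7 benzoate already in place. The diene is a D-mannose-derived chain (C5, C4, C3 from mannose C2–C4; C6 from a Felkin-controlled alkenyllithium addition) whose O3/O4 trans-diol sits in a butane-2,3-diacetal that holds both alkene arms gauche. The O5 benzoate follows by axial-selective orthoester opening.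

Key step: step 7

Remark: the target locants C1–C7 defined above are used for every intermediate; the target is the (3R,4S,5R,6R) isomer.

Step 1
Reactants: 1 methyl α-D-mannopyranoside
Product: 2 methyl 3,4-O-[(2S,3S)-2,3-dimethoxybutane-2,3-diyl]-α-D-mannopyranoside
Conditions: butane-2,3-dione, HC(OMe)3, CSA (cat.), MeOH, reflux
Reagents that add atoms: butane-2,3-dione (CC(=O)C(C)=O); methanol (CO)
Why: Ley butane-2,3-diacetal protection (acid-catalysed acetalisation): only the trans-diequatorial O3/O4 diol can form the trans-fused 1,4-dioxane with both methoxy groups axial (anomeric effect), so O2–H and O6–H should stay free and the two acetal carbons are set (S,S) under thermodynamic control.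

Step 2
Reactants: 2 methyl 3,4-O-[(2S,3S)-2,3-dimethoxybutane-2,3-diyl]-α-D-mannopyranoside
Product: 3 methyl 6-deoxy-6-iodo-3,4-O-[(2S,3S)-2,3-dimethoxybutane-2,3-diyl]-α-D-mannopyranoside
Conditions: I2, PPh3, imidazole, toluene, 70 °C
Reagents that add atoms: iodine (II)
Why: Garegg–Samuelsson (Appel-type) iodination: the alkoxyphosphonium ion forms fastest at the primary O6 and is displaced by iodide in an SN2 step, while the axial secondary O2–H should remain untouched.

Step 3
Reactants: 3 methyl 6-deoxy-6-iodo-3,4-O-[(2S,3S)-2,3-dimethoxybutane-2,3-diyl]-α-D-mannopyranoside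
Product: 4 methyl 6-deoxy-6-iodo-3,4-O-[(2S,3S)-2,3-dimethoxybutane-2,3-diyl]-2-O-triethylsilyl-α-D-mannopyranoside
Conditions: Et3SiCl, imidazole, DMF, rt
Reagents that add atoms: chlorotriethylsilane (CC[Si](Cl)(CC)CC)
Why: Silyl ether formation on the only free hydroxyl; the non-chelating triethylsilyl group is chosen to steer the later carbonyl addition and to be lost under mild acid.

Step 4
Reactants: 4 methyl 6-deoxy-6-iodo-3,4-O-[(2S,3S)-2,3-dimethoxybutane-2,3-diyl]-2-O-triethylsilyl-α-D-mannopyranoside
Product: 5 5,6-dideoxy-3,4-O-[(2S,3S)-2,3-dimethoxybutane-2,3-diyl]-2-O-triethylsilyl-aldehydo-D-lyxo-hex-5-enose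
Conditions: Zn dust (activated), THF/H2O 9:1, sonication, 40 °C
Reagents that add atoms: none
Why: Bernet–Vasella reductive fragmentation: zinc inserts into the C6–I bond and Grob-type β-elimination opens the pyranoside, giving the vinyl group (target C2) and the aldehyde (target C6) without touching the three sugar stereocentres (target C5, C4, C3).

Step 5
Reactants: 5 5,6-dideoxy-3,4-O-[(2S,3S)-2,3-dimethoxybutane-2,3-diyl]-2-O-triethylsilyl-aldehydo-D-lyxo-hex-5-enose; 6 2-bromoprop-2-en-1-ol
Product: 9 5,6-anti diene triol (free O5–H/O6–H/O7–H; O3/O4 butane-2,3-diacetal), via dilithio reagent 7 (not isolated), via silyl ether adduct 8 (not isolated)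
Conditions: 6, t-BuLi (3 equiv per 6), Et2O, −78 to 0 °C; then 5, −78 °C; aq. NH4Cl; then PPTS, MeOH, rt
Reagents that add atoms: none
Why: Bromine–lithium exchange gives the dilithio 2-lithioallyl alkoxide, which adds 1,2 to the aldehyde; the polar Felkin–Anh (Cornforth) transition state places the nucleophile anti to the non-chelating α-silyloxy group and should set C6 as the 5,6-anti (later ring-cis) carbinol, and mild acidic methanolysis then removes the silyl group while the diacetal survives.

Step 6
Reactants: 9 5,6-anti diene triol (free O5–H/O6–H/O7–H; O3/O4 butane-2,3-diacetal)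
Product: 10 diene diol 7-O-benzoate
Conditions: BzCl (1.05 equiv), 2,4,6-collidine, CH2Cl2, −40 °C
Reagents that add atoms: benzoyl chloride (O=C(Cl)c1ccccc1)
Why: Kinetically selective esterification of the unhindered primary allylic O7–H over the two secondary hydroxyls at low temperature.

Step 7
Reactants: 10 diene diol 7-O-benzoate
Product: 11 cyclohexene 5,6-cis-diol 7-O-benzoate (O3/O4 butane-2,3-diacetal)
Conditions: second-generation Grubbs catalyst (H2IMes)(PCy3)Cl2Ru=CHPh (10 mol%), toluene (0.005 M), 80 °C
Reagents that add atoms: none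
Why: The ruthenium benzylidene loads onto the unhindered C2 vinyl group, the new alkylidene adds [2+2] across the 1,1-disubstituted C1 methylene alkene, and cycloreversion of the ruthenacyclobutane releases the C1=C2 bond while the ruthenium methylidene sheds ethylene on the next turnover (Chauvin mechanism). The closest known reaction type is ring-closing metathesis of carbohydrate-derived 1,7-dienes to carbasugar cyclohexenes with a trisubstituted alkene. The six-membered ring C1–C6 is closed by joining the two chain termini through the new C1=C2 double bond, whose cis geometry is dictated by the ring size. No stereocentre is formed, and C3–C6 pass through unchanged because only sp2 carbons react. The step needs cyclisation to outrun oligomerisation at the C2 vinyl group and ruthenium hydride isomerisation of the allylic alcohol; high dilution, the trans-diequatorial dioxane that keeps the C2 and C5 branches gauche, and the free allylic O6–H should secure this.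

Step 8
Reactants: 11 cyclohexene 5,6-cis-diol 7-O-benzoate (O3/O4 butane-2,3-diacetal)
Product: 14 [(3R,4S,5R,6R)-5-(benzoyloxy)-3,4,6-trihydroxycyclohex-1-en-1-yl]methyl benzoate, via cyclic orthobenzoate 12 (not isolated), via diacetal-protected dibenzoate 13 (not isolated)
Conditions: PhC(OMe)3, CSA (cat.), CH2Cl2, rt; then TFA/H2O 9:1, 0 °C to rt
Reagents that add atoms: trimethyl orthobenzoate (COC(OC)(OC)c1ccccc1); water (O)
Why: Cyclic orthoester formation on the cis-5,6-diol and acid hydrolysis: the hemiorthoester should collapse under stereoelectronic control to the ester of the axial oxygen (O5, axial while the trans-fused diacetal still locks the half-chair) and the pseudo-equatorial C6 alcohol, after which the same aqueous acid hydrolyses the butane-2,3-diacetal to free O3–H and O4–H.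

Compound list
1 | methyl α-D-mannopyranoside | CO[C@H]1O[C@H](CO)[C@@H](O)[C@H](O)[C@@H]1O | starting material
2 | methyl 3,4-O-[(2S,3S)-2,3-dimethoxybutane-2,3-diyl]-α-D-mannopyranoside | CO[C@H]1O[C@H](CO)[C@H]2O[C@](C)(OC)[C@@](C)(OC)O[C@@H]2[C@@H]1O | intermediate
3 | methyl 6-deoxy-6-iodo-3,4-O-[(2S,3S)-2,3-dimethoxybutane-2,3-diyl]-α-D-mannopyranoside | CO[C@H]1O[C@H](CI)[C@H]2O[C@](C)(OC)[C@@](C)(OC)O[C@@H]2[C@@H]1O | intermediate
4 | methyl 6-deoxy-6-iodo-3,4-O-[(2S,3S)-2,3-dimethoxybutane-2,3-diyl]-2-O-triethylsilyl-α-D-mannopyranoside | CO[C@H]1O[C@H](CI)[C@H]2O[C@](C)(OC)[C@@](C)(OC)O[C@@H]2[C@@H]1O[Si](CC)(CC)CC | intermediate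
5 | 5,6-dideoxy-3,4-O-[(2S,3S)-2,3-dimethoxybutane-2,3-diyl]-2-O-triethylsilyl-aldehydo-D-lyxo-hex-5-enose (aldehyde carbon = target C6, vinyl CH = target C2) | O=C[C@@H](O[Si](CC)(CC)CC)[C@H]1O[C@](C)(OC)[C@@](C)(OC)O[C@@H]1C=C | intermediate
6 | 2-bromoprop-2-en-1-ol | OCC(Br)=C | starting material
7 | dilithio reagent: lithium 2-lithioprop-2-en-1-olate | [Li]OCC([Li])=C | intermediate
8 | silyl ether adduct: acyclic 1,7-diene with C1(=CH2) bearing C7H2OH, C6–OH anti to C5–OSiEt3, O3/O4 as trans butane-2,3-diacetal, C2H=CH2 | C=C(CO)[C@@H](O)[C@@H](O[Si](CC)(CC)CC)[C@H]1O[C@](C)(OC)[C@@](C)(OC)O[C@@H]1C=C | intermediate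
9 | 5,6-anti diene triol: as 8 with free O5–H (free O5–H/O6–H/O7–H; O3/O4 butane-2,3-diacetal) | C=C(CO)[C@@H](O)[C@@H](O)[C@H]1O[C@](C)(OC)[C@@](C)(OC)O[C@@H]1C=C | intermediate
10 | diene diol 7-O-benzoate: as 9 with O7 benzoylated | C=C(COC(=O)c1ccccc1)[C@@H](O)[C@@H](O)[C@H]1O[C@](C)(OC)[C@@](C)(OC)O[C@@H]1C=C | intermediate
11 | cyclohexene 5,6-cis-diol 7-O-benzoate: target ring with C1=C2, O3/O4 trans butane-2,3-diacetal, free O5–H (axial) and O6–H, configurations at C3–C6 as in the target | O=C(OCC1=C[C@H]2O[C@](C)(OC)[C@@](C)(OC)O[C@@H]2[C@H](O)[C@@H]1O)c1ccccc1 | intermediate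
12 | cyclic orthobenzoate: 2-methoxy-2-phenyl-1,3-dioxolane across O5/O6 of 11 (mixture at the orthoester carbon) | O=C(OCC1=C[C@H]2O[C@](C)(OC)[C@@](C)(OC)O[C@@H]2[C@@H]3OC(OC)(c4ccccc4)O[C@H]13)c1ccccc1 | intermediate
13 | diacetal-protected dibenzoate: 11 with O5 benzoylated and O6–H free | O=C(OCC1=C[C@H]2O[C@](C)(OC)[C@@](C)(OC)O[C@@H]2[C@H](OC(=O)c2ccccc2)[C@@H]1O)c1ccccc1 | intermediate
14 | [(3R,4S,5R,6R)-5-(benzoyloxy)-3,4,6-trihydroxycyclohex-1-en-1-yl]methyl benzoate | O=C(OCC1=C[C@@H](O)[C@H](O)[C@H](OC(=O)c2ccccc2)[C@@H]1O)c1ccccc1 | target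

Total steps: 8. Longest linear sequence: 8 steps (1 to 14); 2-bromoprop-2-en-1-ol (6) enters directly in step 5.

Steps most likely to fail

1. Step 5. What may go wrong: poor facial selectivity in the addition to the α-silyloxy aldehyde, anti-Felkin attack eroding the 5,6-anti relationship. The fallback sets out from aldehyde 5 and rejoins the route at diol 11, setting C6 by ring-controlled reduction instead of acyclic addition. The addition would be worked up without acid so that the silyl ether stays, giving the C6-epimeric silyl ether diol F1. Selective benzoylation of O7–H (BzCl, 2,4,6-collidine, −40 °C) would give the C6-epimeric benzoate F2, and ring-closing metathesis as in step 7 the C6-epimeric cyclohexenols F3. Dess–Martin oxidation would converge both epimers on the cyclohexenone F4. Luche reduction (NaBH4, CeCl3·7H2O, MeOH, −78 °C) should deliver hydride axially, anti to the axial O5 silyl ether, giving the 5,6-cis alcohol F5. PPTS in MeOH would then remove the silyl group to give 11.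

2. Step 7. What may go wrong: slow ring closure at the hindered, allylically oxygenated 1,1-disubstituted C1 alkene, with oligomerisation through the C2 vinyl group and isomerisation of the allylic alcohol taking over. The fallback sets out from aldehyde 5 and rejoins the route at diol 11; it closes the ring on an unhindered diene and introduces C7 afterwards. Vinylmagnesium bromide (CH2=CHMgBr, THF, −78 °C) would give the C6-epimeric divinyl carbinol F6, whose two monosubstituted alkenes should close readily (second-generation Grubbs catalyst, CH2Cl2, 40 °C) to the C7-free cyclohexenol F7. Dess–Martin oxidation would give the enone F8, and a Morita–Baylis–Hillman reaction with aqueous formaldehyde (imidazole, THF/H2O, rt) would install C7 at C1 as the hydroxymethyl enone F9. Benzoylation (BzCl, pyridine) would give the cyclohexenone F4 of the first fallback, which is reduced to the 5,6-cis alcohol F5 and desilylated to 11 as described there.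

3. Step 8. What may go wrong: loss of regiocontrol in the orthoester opening, or acid-promoted benzoyl migration from O5 to O6 or O4 during diacetal hydrolysis. The fallback sets out from diol 11 and rejoins the route at target 14, replacing stereoelectronic control by protecting-group differentiation. The more accessible pseudo-equatorial allylic O6–H would be silylated (TBSCl, imidazole, DMF, 0 °C) to the 6-O-silyl ether F10. The axial O5–H would then be benzoylated (BzCl, DMAP, pyridine) to the fully protected dibenzoate F11, and TFA/H2O 9:1 would remove the silyl ether and the diacetal together to give 14.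

Further compounds
F1 | step 5 | C6-epimeric silyl ether diol (8 and its C6 epimer) | C=C(CO)C(O)[C@@H](O[Si](CC)(CC)CC)[C@H]1O[C@](C)(OC)[C@@](C)(OC)O[C@@H]1C=C
F2 | step 5 | C6-epimeric benzoate (7-O-benzoyl F1) | C=C(COC(=O)c1ccccc1)C(O)[C@@H](O[Si](CC)(CC)CC)[C@H]1O[C@](C)(OC)[C@@](C)(OC)O[C@@H]1C=C
F3 | step 5 | C6-epimeric cyclohexenols (5-O-triethylsilyl, 7-O-benzoyl, O3/O4 diacetal) | O=C(OCC1=C[C@H]2O[C@](C)(OC)[C@@](C)(OC)O[C@@H]2[C@H](O[Si](CC)(CC)CC)C1O)c1ccccc1
F4 | step 5 | cyclohexenone (C6 ketone, C1=C2, 7-O-benzoyl, 5-O-triethylsilyl, O3/O4 diacetal) | O=C1C(COC(=O)c3ccccc3)=C[C@H]2O[C@](C)(OC)[C@@](C)(OC)O[C@@H]2[C@@H]1O[Si](CC)(CC)CC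
F5 | step 5 | 5,6-cis alcohol (5-O-triethylsilyl ether of 11) | O=C(OCC1=C[C@H]2O[C@](C)(OC)[C@@](C)(OC)O[C@@H]2[C@H](O[Si](CC)(CC)CC)[C@@H]1O)c1ccccc1
F6 | step 7 | C6-epimeric divinyl carbinol | C=CC(O)[C@@H](O[Si](CC)(CC)CC)[C@H]1O[C@](C)(OC)[C@@](C)(OC)O[C@@H]1C=C
F7 | step 7 | C7-free cyclohexenol (C6 epimers, 5-O-triethylsilyl, O3/O4 diacetal) | OC1C=C[C@H]2O[C@](C)(OC)[C@@](C)(OC)O[C@@H]2[C@@H]1O[Si](CC)(CC)CC
F8 | step 7 | enone (C6 ketone, C1=C2, no C7) | O=C1C=C[C@H]2O[C@](C)(OC)[C@@](C)(OC)O[C@@H]2[C@@H]1O[Si](CC)(CC)CC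
F9 | step 7 | hydroxymethyl enone (C7H2OH on C1) | O=C1C(CO)=C[C@H]2O[C@](C)(OC)[C@@](C)(OC)O[C@@H]2[C@@H]1O[Si](CC)(CC)CC
F10 | step 8 | 6-O-silyl ether (6-O-tert-butyldimethylsilyl 11) | O=C(OCC1=C[C@H]2O[C@](C)(OC)[C@@](C)(OC)O[C@@H]2[C@H](O)[C@@H]1O[Si](C)(C)C(C)(C)C)c1ccccc1
F11 | step 8 | fully protected dibenzoate (5-O-benzoyl-6-O-tert-butyldimethylsilyl 11) | O=C(OCC1=C[C@H]2O[C@](C)(OC)[C@@](C)(OC)O[C@@H]2[C@H](OC(=O)c2ccccc2)[C@@H]1O[Si](C)(C)C(C)(C)C)c1ccccc1
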